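**Analysis of the target**

Target 25 is a drimane: a trans-fused decalin (ring A = C1–C5, C10; ring B = C5–C10) with the gem-dimethyl group on C4, the angular methyl on C10, carboxylic acids C11 (on C9) and C12 (on C8), and a (2E,4E,6E)-octa-2,4,6-trienoate on the C6 oxygen. Five contiguous stereocentres lie on ring B: C5 (H α), C6 (O β), C8 (CO2H β), C9 (CO2H β) and C10 (CH3 β), i.e. 5S,6R,8S,9S,10S. In a chair ring B the C10 methyl, the C8 carboxyl and the C6 acyloxy group are all axial on the β face. The C8 centre is therefore the less stable epimer: it has to be made under kinetic control and kept away from enolising conditions afterwards. The trienoate cannot survive hydrogenation, and at the end it has to be distinguished from two free acids. A free 6β-hydroxyl next to a C12 carboxyl derivative on a saturated C8 would close to a bridged γ-lactone, so the oxygen must be acylated while C8 is still trigonal. The quaternary C10, wedged between C9 and the neopentyl C5, is the hardest carbon to build. The route rests on one feature: C6 is the only oxygenated ring carbon and is flanked by C5 and C7, so it can be brought in as carbon monoxide 11 between C5 of a cyclopropane (C5–C9–C10) and the terminal carbon C7 of an alkenyl group on C9.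

**Retrosynthetic reasoning**

25 ⇒ 24. The two acids are traced back to one cyclic anhydride, 24 (cut: one acyl C–O bond, hydrolysis). A diester would need saponification in the presence of the trienoate; an anhydride needs only neutral hydrolysis. The cis-fused anhydride also holds the axial C8 centre cis to C9 until the last step.

24 ⇒ 22 + 23. The C2′=C3′ bond of the side chain is cut (Horner–Wadsworth–Emmons). The triene cannot be present when the ring alkene is hydrogenated, and the hindered axial 6β-oxygen is easier to acylate with the small phosphonoacetic acid 20 than with a trienoic acid. The forward step must be E-selective and must not enolise the anhydride.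

22 ⇒ 21. The C8–H and C9–H bonds are removed, giving the C8=C9 alkene of a dialkylmaleic anhydride. Syn addition of hydrogen from the open α face sets both centres at once; equilibration could never deliver the axial C8 configuration.

21 ⇒ 19 + 20. The C6–O acyl bond is cut. Acylation has to come before saturation, because only while C8 is trigonal is lactonisation onto C12 impossible (it would need a bridgehead alkene).

19 ⇒ 15. The C6–H bond is cut (ketone reduction). The forward step needs hydride on the α face and must leave the anhydride intact.

15 ⇒ 14. C5 is epimerised through the enol of the C6 ketone. This is placed at the anhydride stage on purpose. In a 6-oxo-8-ene diester the C7 hydrogens are the most acidic in the molecule, and base would move the alkene into conjugation with the ketone. The five-membered maleic anhydride is expected to anchor the alkene at C8=C9, which suffices provided it outweighs conjugation of the alkene with the ketone.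

14 ⇒ 12. The anhydride is traced to a di-tert-butyl diester, so that acid alone frees both carboxyls next to the ketone.

12 ⇒ 10 + 11 (key disconnection). The C5–C6 and C6–C7 bonds are cut and C6 leaves as carbon monoxide 11. Ring B disappears and a bicyclo[4.1.0]heptane remains in which C10 is already quaternary and stereodefined. The forward step must open the C9–C5 bond and not C9–C10, and take up exactly one molecule of 11.

10 ⇒ 9 ⇒ 6 + 7. The C7=C8 alkene is cut (Wittig methylenation of keto ester 9), then the C8–C9 bond (acylation of the ester enolate 8 with oxalate 7). The enolate carbon becomes trigonal again later, so its configuration does not matter.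

6 ⇒ 4 + 5. Both cyclopropane bonds to C9 are cut (asymmetric carbene transfer from diazoacetate 5 to alkene 4). This is where C10 is set, on a simple alkene and before any ring B exists.

4 ⇒ 2 ⇒ 1. The alkene comes from ketone 1 by a Shapiro reaction through hydrazone 2 and vinyllithium 3; only one α-carbon of 1 carries hydrogen, so the alkene position is unambiguous.

**Alternatives that were turned down**

Alternative 1: Disconnection of C9–C10 and C5–C6 by an enone–alkene [2+2] photocycloaddition, followed by retro-aldol cleavage of C6–C9, from enone A1 and silyloxycyclobutene diester A2.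
- Forward key step: irradiation of A1 with A2 gives the bicyclo[2.2.0]hexane A3; desilylation then lets the C6 alkoxide expel the C9 ester enolate and opens ring B as a 6-ketone.
- For: the C9–C10 bond at the quaternary centre and C5–C6 form in one step, and the donor (silyloxy) and acceptor (ester) on the alkene direct the same regiochemistry. C8 and C9 arrive saturated, so no tetrasubstituted alkene needs hydrogenating; on this point it is stronger than the chosen route.
- Against: the carbonyl of A1 ends up on C1 and must be removed in the presence of the C6 ketone. The biradical must close between the methyl-bearing α-carbon of A1 and a fully substituted strained alkene carbon, where reversion is the usual outcome. The absolute configuration at C10 depends on the single stereocentre of A2, which itself needs an asymmetric synthesis. A3 is cis-fused, so C5 still needs epimerising, and C9 is set by protonation, which in 8-carbonyl drimanes tends to the wrong, axial epimer.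
- Comparison: more bonds in the key step, but more corrective steps after it. The chosen route sets C10 by a catalyst on a simple alkene and fixes C8 and C9 together by one syn hydrogenation.

Alternative 2: Disconnection of C8–C12 and C9–C11, both carboxyl carbons coming from carbon monoxide 11, from the dinor alkenol A4.
- Forward key step: a divalent palladium catalyst with a copper reoxidant under 11 in an alcohol turns the 6β-hydroxyl into an alkoxycarbonyl palladium species, which adds across C8=C9 from the β face; a second insertion and alcoholysis give lactone ester A5.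
- For: the hydroxyl delivers both carboxyl carbons syn on the β face, exactly the C6/C8/C9 relationship of 25, with no hydrogenation and no C5 epimerisation. On stereocontrol at C8 and C9 it is stronger than the chosen route.
- Against: A5 is the bridged lactone that 25 must not become. Reaching 25 means opening it, acylating the hindered 6β-hydroxyl while C12 is a free acid (the hydroxy acid recloses), and then cleaving a methyl ester next to the trienoate. A4, an enantiopure trans-octalinol with the quaternary C10, needs its own asymmetric synthesis, so the hardest carbon is only moved upstream.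
- Comparison: the chosen route carries both carboxyl carbons from the start, frees them by neutral hydrolysis, and acylates O6 before C8 is saturated.

Alternative 3: Disconnection of C5–C10 and C8–C9 by an intramolecular Diels–Alder reaction of the open-chain silyloxydiene enoyl imide A6.
- Forward key step: a cationic divalent copper bis(oxazoline) Lewis acid binds the imide of A6 and the tethered diene adds, closing rings A and B to A7.
- For: both rings and four stereocentres (C5, C8, C9, C10) are set in one catalytic enantioselective step, with the trans ring fusion directly and C11 and C12 differentiated. On step economy of stereocentres it is clearly stronger than the chosen route.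
- Against: the dienophile is a β,β-disubstituted enoyl imide, a poorly reactive class for this catalysis. The C5–C10 bond joins a carbon next to the gem-dimethyl C4 to a carbon that becomes quaternary, the most congested bond of the molecule. Three alkene geometries of A6 and the endo orientation of the imide must all be right, and A6 needs a long linear synthesis with a Z-selective silyl dienol ether. The axial C8 ester must then survive imide cleavage.
- Comparison: the chosen route makes the congested C10 early by an intermolecular cyclopropanation and forms only bonds to an unhindered acyl carbon in its key step, from a precursor five steps from a commercial ketone.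

Key step: step 6

Remark on the chemistry: the bis(oxazoline) ligand is used as the enantiomer that delivers the (1S) cyclopropane 6. Racemic 1 is used because its stereocentre becomes trigonal in step 2.

**Route**

Step 1
Reactants: 1 2,2,6-trimethylcyclohexan-1-one
Product: 2 N′-(2,2,6-trimethylcyclohexylidene)-2,4,6-tri(propan-2-yl)benzenesulfonohydrazide
Conditions: 2,4,6-(i-Pr)3C6H2SO2NHNH2, HCl (cat.), MeCN, rt
Reagents that add atoms: 2,4,6-tri(propan-2-yl)benzenesulfonohydrazide, CC(C)c1cc(C(C)C)c(S(=O)(=O)NN)c(C(C)C)c1
Why: Acid-catalysed condensation of a ketone with a sulfonyl hydrazide; hindered 2,2-disubstituted cyclohexanones are an established substrate class for trisylhydrazone formation.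

Step 2
Reactants: 2 N′-(2,2,6-trimethylcyclohexylidene)-2,4,6-tri(propan-2-yl)benzenesulfonohydrazide
Product: 4 1,3,3-trimethylcyclohex-1-ene, via vinyllithium 3 (not isolated)
Conditions: n-BuLi (2.2 equiv), TMEDA, THF/hexane, −78 → 0 °C; then H2O
Reagents that add atoms: none
Why: Shapiro reaction: the hydrazone dianion can form only at the methyl-bearing α-carbon, loss of sulfinate and N2 gives vinyllithium 3, and protonation gives the trisubstituted alkene 4, which is isolated by distillation.

Step 3
Reactants: 4 1,3,3-trimethylcyclohex-1-ene; 5 tert-butyl 2-diazoacetate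
Product: 6 tert-butyl (1S,6R,7S)-1,5,5-trimethylbicyclo[4.1.0]heptane-7-carboxylate (ester exo)
Conditions: 4 (3 equiv), (CuOTf)2·C6H6 (1 mol %), 2,2′-(propane-2,2-diyl)bis(4-tert-butyl-4,5-dihydro-1,3-oxazole) (2.2 mol %, enantiomer as required for 6), CH2Cl2, rt, slow addition of 5
Reagents that add atoms: none
Why: Asymmetric cyclopropanation by carbene transfer from a monovalent copper bis(oxazoline) carbene, a catalyst class that accepts trisubstituted alkenes. Syn addition puts the ring hydrogen cis to the angular methyl, and the tert-butyl groups of the ligand select the alkene face, which sets the quaternary carbon (drimane C10). The bulky ester goes exo; any endo isomer converges in step 4.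

Step 4
Reactants: 6 tert-butyl (1S,6R,7S)-1,5,5-trimethylbicyclo[4.1.0]heptane-7-carboxylate; 7 di-tert-butyl oxalate
Product: 9 tert-butyl (1S,6R,7R)-7-(2-tert-butoxy-2-oxoacetyl)-1,5,5-trimethylbicyclo[4.1.0]heptane-7-carboxylate, via lithium ester enolate 8 (not isolated)
Conditions: LiN(i-Pr)2 (1.2 equiv), THF, −78 → −30 °C; then added to 7 (2 equiv), THF, −78 → 0 °C; aq. NH4Cl
Reagents that add atoms: none
Why: Claisen-type acylation of an ester enolate by a non-enolisable oxalate; tert-butyl cyclopropanecarboxylate enolates are stable at low temperature, and inverse addition to excess 7 prevents a second addition to the new ketone. The electrophile enters on the exo face, away from ring A and its gem-dimethyl group; this centre is erased again in step 6.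

Step 5
Reactants: 9 tert-butyl (1S,6R,7R)-7-(2-tert-butoxy-2-oxoacetyl)-1,5,5-trimethylbicyclo[4.1.0]heptane-7-carboxylate
Product: 10 tert-butyl (1S,6R,7R)-7-(3-tert-butoxy-3-oxoprop-1-en-2-yl)-1,5,5-trimethylbicyclo[4.1.0]heptane-7-carboxylate
Conditions: Ph3PCH3Br, KN(SiMe3)2, THF, 0 °C; then 9, −78 °C → rt
Reagents that add atoms: methyltriphenylphosphonium bromide, C[P+](c1ccccc1)(c1ccccc1)c1ccccc1.[Br-]
Why: Wittig methylenation; the ketone of an α-keto ester is the most electrophilic carbonyl present, 9 has no enolisable hydrogen, and the tert-butyl esters are inert to the ylide.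

Step 6
Reactants: 10 tert-butyl (1S,6R,7R)-7-(3-tert-butoxy-3-oxoprop-1-en-2-yl)-1,5,5-trimethylbicyclo[4.1.0]heptane-7-carboxylate; 11 carbon monoxide
Product: 12 di-tert-butyl (5R,10S)-6-oxodrim-8-ene-11,12-dioate (5-epi, cis-fused)
Conditions: [Rh(CO)2Cl]2 (5 mol %), 11 (1 atm), toluene, 90 °C
Reagents that add atoms: none
Why: The acrylate alkene C7=C8 binds monovalent rhodium, which adds oxidatively into the adjacent C9–C5 bond to give a trivalent rhodacycle with a σ-alkyl at C5 and a π-allyl over C7–C8–C9; 11 inserts into the Rh–C5 bond and acyl–allyl reductive elimination at C7 releases 12. The closest known reaction type is the rhodium-, cobalt- or iron-carbonyl-mediated [5+1] carbonylation of vinylcyclopropanes to cyclohex-3-enones. Ring B is closed as a six-membered carbocycle by reductive elimination from a seven-membered acyl rhodacycle, a three-atom expansion of the cyclopropane in which C5–C6 and C6–C7 are made and C5–C9 is lost; elimination at C9 would require a cyclobutanone. No new stereocentre is formed: C5 keeps its configuration because oxidative addition and migratory insertion proceed with retention at carbon, C10 is not touched and C9 becomes trigonal, so the product is cis-fused. The step needs cleavage of C9–C5 and not C9–C10; the metal should go to C5, which bears a hydrogen, and avoid the quaternary C10. The alkyl at C5 has no β-hydrogen, since C4 and C10 are both quaternary, so β-hydride elimination cannot divert the rhodacycle. The atmosphere of 11 disfavours direct C5–C7 coupling to a cyclopentene. The alkene is left at C8=C9, where the anhydride needs it.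

Step 7
Reactants: 12 di-tert-butyl (5R,10S)-6-oxodrim-8-ene-11,12-dioate
Product: 14 (5R,10S)-6-oxodrim-8-ene-11,12-dioic anhydride (cis-fused), via cis-fused keto diacid 13 (not isolated)
Conditions: CF3CO2H/CH2Cl2 (1:2), 0 °C → rt; evaporation from toluene
Reagents that add atoms: none
Why: Acidolysis of tert-butyl esters; the resulting cis diacid on a tetrasubstituted alkene is a dialkylmaleic acid, which dehydrates to the five-membered anhydride on concentration. Acid is used so that the very acidic C7 hydrogens never meet base.

Step 8
Reactants: 14 (5R,10S)-6-oxodrim-8-ene-11,12-dioic anhydride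
Product: 15 (5S,10S)-6-oxodrim-8-ene-11,12-dioic anhydride (trans-fused)
Conditions: TsOH (anhydrous, 0.2 equiv), toluene, 90 °C
Reagents that add atoms: none
Why: Acid-catalysed enolisation toward C5 and reprotonation under thermodynamic control should give the trans-fused ketone, the stable ring fusion of 6-oxo steroids and terpenoids bearing an angular methyl; this sets C5 (5S, H α). The five-membered maleic anhydride is expected to be the stable alkene tautomer against the ketone-conjugated 7-ene, so enolisation toward C7 should return the same compound and the alkene should stay at C8=C9.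

Step 9
Reactants: 15 (5S,10S)-6-oxodrim-8-ene-11,12-dioic anhydride
Product: 19 (5S,6R,10S)-6-hydroxydrim-8-ene-11,12-dioic anhydride, via disodium keto dicarboxylate 16 (not isolated), via disodium hydroxy dicarboxylate 17 (not isolated), via hydroxy diacid 18 (not isolated)
Conditions: NaOH (2.0 equiv), THF/H2O, 0 °C; NaBH4 (2 equiv), 0 °C; then 2 M HCl to pH 1; toluene, 50 °C
Reagents that add atoms: none
Why: Hydroxide opens the anhydride to a dicarboxylate that NaBH4 cannot reduce, so only the C6 ketone reacts; hydride adds from the α face because the axial C10 and 4β methyl groups screen the β face, giving the axial 6β-alcohol (6R). Acidification gives a dialkylmaleic acid that recloses to 19 on its own, and no lactone can form while C8 is trigonal (Bredt's rule); the reduction is run cold and without excess hydroxide so that the alkene does not drift toward the ketone first.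

Step 10
Reactants: 19 (5S,6R,10S)-6-hydroxydrim-8-ene-11,12-dioic anhydride; 20 2-(diethoxyphosphoryl)acetic acid
Product: 21 (5S,6R,10S)-6-[2-(diethoxyphosphoryl)acetoxy]drim-8-ene-11,12-dioic anhydride
Conditions: DCC (1.5 equiv), DMAP (0.1 equiv), CH2Cl2, 0 °C → rt
Reagents that add atoms: none
Why: Steglich esterification; the activated phosphonoacetic acid is a small, very reactive acyl donor (it can react through a phosphoryl ketene) and acylates the hindered axial alcohol, whereas a dialkylmaleic anhydride is a poor, reversible acyl donor and does not self-condense. Only a catalytic weak base is present, so deprotonation at C7 and β-elimination of the new acyloxy group are avoided.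

Step 11
Reactants: 21 (5S,6R,10S)-6-[2-(diethoxyphosphoryl)acetoxy]drim-8-ene-11,12-dioic anhydride
Product: 22 (5S,6R,8S,9S,10S)-6-[2-(diethoxyphosphoryl)acetoxy]drimane-11,12-dioic anhydride (8α-H, 9α-H)
Conditions: H2 (50 atm), 10% Pd/C, EtOAc, 40 °C
Reagents that add atoms: none
Why: Heterogeneous syn hydrogenation of a dialkylmaleic anhydride to the cis-succinic anhydride, the reaction that converts tetrahydrophthalic into cis-hexahydrophthalic anhydride; pressure compensates for the tetrasubstituted alkene. The alkene adsorbs on its α face because the β face carries the axial C10 methyl next to C9 and the axial 6β-acyloxy group, so both hydrogens arrive from below and set C8 and C9 (8S,9S) together.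

Step 12
Reactants: 22 (5S,6R,8S,9S,10S)-6-[2-(diethoxyphosphoryl)acetoxy]drimane-11,12-dioic anhydride; 23 (2E,4E)-hexa-2,4-dienal
Product: 24 (5S,6R,8S,9S,10S)-6-[(2E,4E,6E)-octa-2,4,6-trienoyloxy]drimane-11,12-dioic anhydride
Conditions: LiCl (1.5 equiv), i-Pr2NEt (1.2 equiv), MeCN, rt
Reagents that add atoms: none
Why: Horner–Wadsworth–Emmons olefination under Masamune–Roush conditions; lithium chelation makes the phosphonoacetate acidic enough for a tertiary amine, which is too weak to enolise the anhydride and so leaves the axial C8 centre alone. Stabilised phosphonates give the E alkene with enals, and the two alkenes of 23 are carried over unchanged, giving the (2E,4E,6E) ester.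

Step 13
Reactants: 24 (5S,6R,8S,9S,10S)-6-[(2E,4E,6E)-octa-2,4,6-trienoyloxy]drimane-11,12-dioic anhydride
Product: 25 (5S,6R,8S,9S,10S)-6-[(2E,4E,6E)-octa-2,4,6-trienoyloxy]drimane-11,12-dioic acid
Conditions: THF/H2O (3:1), rt; freeze-drying
Reagents that add atoms: water, O
Why: Neutral hydrolysis of a cyclic succinic-type anhydride, which is far more electrophilic than the conjugated ester at C6; without acid or base, C8 and C9 cannot epimerise and the triene is untouched.

**Compound list**

1 | 2,2,6-trimethylcyclohexan-1-one (racemic) | CC1CCCC(C)(C)C1=O | starting material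
2 | N′-(2,2,6-trimethylcyclohexylidene)-2,4,6-tri(propan-2-yl)benzenesulfonohydrazide | CC1CCCC(C)(C)C1=NNS(=O)(=O)c1c(C(C)C)cc(C(C)C)cc1C(C)C | intermediate
3 | (2,6,6-trimethylcyclohex-1-en-1-yl)lithium | [Li]C1=C(C)CCCC1(C)C | intermediate
4 | 1,3,3-trimethylcyclohex-1-ene | CC1=CC(C)(C)CCC1 | intermediate
5 | tert-butyl 2-diazoacetate | CC(C)(C)OC(=O)C=[N+]=[N-] | starting material
6 | tert-butyl (1S,6R,7S)-1,5,5-trimethylbicyclo[4.1.0]heptane-7-carboxylate (ester exo, cis to the C1 methyl) | CC(C)(C)OC(=O)[C@H]1[C@@H]2C(C)(C)CCC[C@]12C | intermediate
7 | di-tert-butyl oxalate | CC(C)(C)OC(=O)C(=O)OC(C)(C)C | starting material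
8 | lithium enolate of 6 (lithium tert-butoxy[(1S,6R)-1,5,5-trimethylbicyclo[4.1.0]heptan-7-ylidene]methanolate) | [Li]OC(OC(C)(C)C)=C1[C@@H]2C(C)(C)CCC[C@]12C | intermediate
9 | tert-butyl (1S,6R,7R)-7-(2-tert-butoxy-2-oxoacetyl)-1,5,5-trimethylbicyclo[4.1.0]heptane-7-carboxylate (oxalyl group exo) | CC(C)(C)OC(=O)C(=O)[C@@]1(C(=O)OC(C)(C)C)[C@@H]2C(C)(C)CCC[C@]12C | intermediate
10 | tert-butyl (1S,6R,7R)-7-(3-tert-butoxy-3-oxoprop-1-en-2-yl)-1,5,5-trimethylbicyclo[4.1.0]heptane-7-carboxylate | C=C(C(=O)OC(C)(C)C)[C@@]1(C(=O)OC(C)(C)C)[C@@H]2C(C)(C)CCC[C@]12C | intermediate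
11 | carbon monoxide | [C-]#[O+] | starting material
12 | di-tert-butyl (5R,10S)-6-oxodrim-8-ene-11,12-dioate (5-epi, cis-fused; di-tert-butyl (4aR,8aS)-5,5,8a-trimethyl-4-oxo-3,4,4a,5,6,7,8,8a-octahydronaphthalene-1,2-dicarboxylate) | O=C1CC(C(=O)OC(C)(C)C)=C(C(=O)OC(C)(C)C)[C@@]2(C)CCCC(C)(C)[C@@H]12 | intermediate
13 | (5R,10S)-6-oxodrim-8-ene-11,12-dioic acid (cis-fused) | O=C1CC(C(=O)O)=C(C(=O)O)[C@@]2(C)CCCC(C)(C)[C@@H]12 | intermediate
14 | (5R,10S)-6-oxodrim-8-ene-11,12-dioic anhydride (cis-fused) | O=C1CC2=C(C(=O)OC2=O)[C@@]3(C)CCCC(C)(C)[C@@H]13 | intermediate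
15 | (5S,10S)-6-oxodrim-8-ene-11,12-dioic anhydride (trans-fused) | O=C1CC2=C(C(=O)OC2=O)[C@@]3(C)CCCC(C)(C)[C@H]13 | intermediate
16 | disodium (5S,10S)-6-oxodrim-8-ene-11,12-dioate | O=C1CC(C(=O)[O-])=C(C(=O)[O-])[C@@]2(C)CCCC(C)(C)[C@H]12.[Na+].[Na+] | intermediate
17 | disodium (5S,6R,10S)-6-hydroxydrim-8-ene-11,12-dioate | O[C@@H]1CC(C(=O)[O-])=C(C(=O)[O-])[C@@]2(C)CCCC(C)(C)[C@H]12.[Na+].[Na+] | intermediate
18 | (5S,6R,10S)-6-hydroxydrim-8-ene-11,12-dioic acid | O[C@@H]1CC(C(=O)O)=C(C(=O)O)[C@@]2(C)CCCC(C)(C)[C@H]12 | intermediate
19 | (5S,6R,10S)-6-hydroxydrim-8-ene-11,12-dioic anhydride (6β-OH) | O[C@@H]1CC2=C(C(=O)OC2=O)[C@@]3(C)CCCC(C)(C)[C@H]13 | intermediate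
20 | 2-(diethoxyphosphoryl)acetic acid | CCOP(=O)(OCC)CC(=O)O | starting material
21 | (5S,6R,10S)-6-[2-(diethoxyphosphoryl)acetoxy]drim-8-ene-11,12-dioic anhydride | CCOP(=O)(OCC)CC(=O)O[C@@H]1CC2=C(C(=O)OC2=O)[C@@]3(C)CCCC(C)(C)[C@H]13 | intermediate
22 | (5S,6R,8S,9S,10S)-6-[2-(diethoxyphosphoryl)acetoxy]drimane-11,12-dioic anhydride | CCOP(=O)(OCC)CC(=O)O[C@@H]1C[C@H]2[C@H](C(=O)OC2=O)[C@@]3(C)CCCC(C)(C)[C@H]13 | intermediate
23 | (2E,4E)-hexa-2,4-dienal | C/C=C/C=C/C=O | starting material
24 | (5S,6R,8S,9S,10S)-6-[(2E,4E,6E)-octa-2,4,6-trienoyloxy]drimane-11,12-dioic anhydride | C/C=C/C=C/C=C/C(=O)O[C@@H]1C[C@H]2[C@H](C(=O)OC2=O)[C@@]3(C)CCCC(C)(C)[C@H]13 | intermediate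
25 | (1S,2S,4R,4aS,8aS)-5,5,8a-trimethyl-4-[(2E,4E,6E)-octa-2,4,6-trienoyloxy]decahydronaphthalene-1,2-dicarboxylic acid (drimane numbering 5S,6R,8S,9S,10S) | C/C=C/C=C/C=C/C(=O)O[C@@H]1C[C@H](C(=O)O)[C@H](C(=O)O)[C@@]2(C)CCCC(C)(C)[C@H]12 | target

**Step count and least certain steps**

Total: 13 steps, all in one line from 1; the longest linear sequence is 13 steps.

Step 6 (key step). Rhodium may fail to enter the C9–C5 bond, which is screened by the fully substituted C9 and the neopentyl C5; it may open C9–C10 instead; or the rhodacycle may collapse without taking up 11, giving a cyclopentene. Fallback, from 10 back to 12: the catalytic rhodium step is replaced by a stoichiometric zerovalent iron template. Irradiation of 10 with Fe(CO)5 under 11 in THF binds the electron-poor acrylate alkene to an Fe(CO)4 fragment; the ring then opens inside this complex to an acyl π-allyl iron carbonyl, so the carbonyl carbon comes from the metal's own ligands, and warming under 11 releases 12. The iron-bound species are carried through in one flask and no compound outside the list is isolated.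

Step 3. Facial selectivity may be poor and carbene dimerisation may outrun transfer, because 4 is a trisubstituted alkene with a quaternary allylic carbon. Fallback, from 6 of insufficient enantiomeric purity (or from racemic material made with Rh2(OAc)4) back to 6: catalyst control is supplemented by a classical resolution. CF3CO2H cleaves the ester to (1S,6R,7S)-1,5,5-trimethylbicyclo[4.1.0]heptane-7-carboxylic acid F1. Its salt with 1-phenylethylamine (enantiomer chosen so that the salt of F1 is the less soluble one), 1-phenylethan-1-aminium (1S,6R,7S)-1,5,5-trimethylbicyclo[4.1.0]heptane-7-carboxylate F2, is crystallised to a single diastereomer. The acid F1 is then liberated and returned to 6 with tert-butyl 2,2,2-trichloroacetimidate and BF3·OEt2 (cat.).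

Step 4. Removal of the shielded endo hydrogen of 6 may be slow, and the fully substituted enolate 8 may be too hindered to attack the bulky oxalate at carbon. Fallback, from 6 (through 8) back to 9: the acylation is replaced by an aldol addition and an oxidation. Enolate 8 is added to tert-butyl glyoxylate, a small and very electrophilic aldehyde, to give tert-butyl (1S,6R,7R)-7-(2-tert-butoxy-1-hydroxy-2-oxoethyl)-1,5,5-trimethylbicyclo[4.1.0]heptane-7-carboxylate F3 as a mixture of carbinol epimers; Dess–Martin periodinane in CH2Cl2 oxidises both to 9.

Step 8. Enolisation toward the hindered C5 may be too slow under acid, or the alkene may drift into conjugation with the ketone while it proceeds, or the trans fusion may not be favoured enough. Fallback, from 12 back to 15: the epimerisation is moved to the diester and run with base, accepting the alkene shift. KOt-Bu (cat.) in t-BuOH equilibrates 12 to di-tert-butyl (5S,10S)-6-oxodrim-7-ene-11,12-dioate F4 (conjugated enone, trans-fused, both C9 epimers). CF3CO2H gives (5S,10S)-6-oxodrim-7-ene-11,12-dioic acid F5, and heating F5 with TsOH in toluene moves the alkene back to C8=C9 as the anhydride closes, giving 15. This answers slow enolisation and alkene drift; it does not help if the trans fusion itself is not preferred.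

Step 12. The anhydride may be enolised at the axial C8 centre, which would epimerise to the more stable equatorial arrangement, or opened by the phosphonate anion. Fallback, from 22 to 25: the last two steps are exchanged. 22 is hydrolysed in THF/H2O to (5S,6R,8S,9S,10S)-6-[2-(diethoxyphosphoryl)acetoxy]drimane-11,12-dioic acid F6, whose carboxylates cannot be enolised. Olefination of F6 with 23 (LiCl, DBU 3.3 equiv, MeCN, rt), then mild acidification, gives 25 directly. Its own risk is acyl transfer from O6 to the neighbouring C12 carboxylate, so the reaction is kept short and cold.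

**Further compounds**

F0 | step 6 | none | none
F1 | step 3 | (1S,6R,7S)-1,5,5-trimethylbicyclo[4.1.0]heptane-7-carboxylic acid | OC(=O)[C@H]1[C@@H]2C(C)(C)CCC[C@]12C
F2 | step 3 | 1-phenylethan-1-aminium (1S,6R,7S)-1,5,5-trimethylbicyclo[4.1.0]heptane-7-carboxylate (hand of the amine not drawn) | CC([NH3+])c1ccccc1.[O-]C(=O)[C@H]1[C@@H]2C(C)(C)CCC[C@]12C
F3 | step 4 | tert-butyl (1S,6R,7R)-7-(2-tert-butoxy-1-hydroxy-2-oxoethyl)-1,5,5-trimethylbicyclo[4.1.0]heptane-7-carboxylate (both carbinol epimers) | CC(C)(C)OC(=O)C(O)[C@@]1(C(=O)OC(C)(C)C)[C@@H]2C(C)(C)CCC[C@]12C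
F4 | step 8 | di-tert-butyl (5S,10S)-6-oxodrim-7-ene-11,12-dioate (trans-fused, both C9 epimers) | O=C1C=C(C(=O)OC(C)(C)C)C(C(=O)OC(C)(C)C)[C@@]2(C)CCCC(C)(C)[C@H]12
F5 | step 8 | (5S,10S)-6-oxodrim-7-ene-11,12-dioic acid (trans-fused, both C9 epimers) | O=C1C=C(C(=O)O)C(C(=O)O)[C@@]2(C)CCCC(C)(C)[C@H]12
F6 | step 12 | (5S,6R,8S,9S,10S)-6-[2-(diethoxyphosphoryl)acetoxy]drimane-11,12-dioic acid | CCOP(=O)(OCC)CC(=O)O[C@@H]1C[C@H](C(=O)O)[C@H](C(=O)O)[C@@]2(C)CCCC(C)(C)[C@H]12
A1 | alternative 1 | 2,4,4-trimethylcyclohex-2-en-1-one | CC1=CC(C)(C)CCC1=O
A2 | alternative 1 | dimethyl 3-[(tert-butyldimethylsilyl)oxy]cyclobut-2-ene-1,2-dicarboxylate (single enantiomer) | COC(=O)[C@@H]1CC(O[Si](C)(C)C(C)(C)C)=C1C(=O)OC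
A3 | alternative 1 | cis-anti-cis photoadduct (silyloxy bicyclo[2.2.0]hexane keto diester) | CC(C)(C)[Si](C)(C)O[C@]13C[C@@H](C(=O)OC)[C@]3(C(=O)OC)[C@@]2(C)C(=O)CCC(C)(C)[C@@H]12
A4 | alternative 2 | 11,12-dinordrim-8-en-6β-ol | O[C@@H]1CC=C[C@@]2(C)CCCC(C)(C)[C@H]12
A5 | alternative 2 | methyl 6β,12-epoxy-12-oxodrimane-11-oate (6β,12-lactone 11-methyl ester) | O=C1O[C@@H]2C[C@H]1[C@H](C(=O)OC)[C@@]3(C)CCCC(C)(C)[C@H]23
A6 | alternative 3 | methyl (2E,4Z,10E)-4-[(tert-butyldimethylsilyl)oxy]-6,6,10-trimethyl-12-oxo-12-(2-oxo-1,3-oxazolidin-3-yl)dodeca-2,4,10-trienoate | O=C1OCCN1C(=O)/C=C(\C)CCCC(C)(C)/C=C(O[Si](C)(C)C(C)(C)C)/C=C/C(=O)OC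
A7 | alternative 3 | trans-fused cycloadduct (6-silyloxy-6-ene, 12-methyl ester, 11-oxazolidinone imide) | CC(C)(C)[Si](C)(C)OC1=C[C@H](C(=O)OC)[C@H](C(=O)N3CCOC3=O)[C@@]2(C)CCCC(C)(C)[C@H]12
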